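The route rests on opening cyclohexanone ring A between the ketone carbon C-1 and the propenyl-bearing C-2. This C(=O)–CH(CH=CHCH3) unit is a β,γ-unsaturated ketone, the retron of an aldehyde C–H addition across a 1,3-diene, and C-2 is an epimerisable, allylic α-carbon. A ruthenium hydride cycloisomerises an acyclic 4-oxo aldehyde carrying a hexa-3,5-dienyl chain (used as an E/Z mixture): in one operation it closes ring A, creates the ketone, the (E)-propenyl group and the C-2 centre, funnelling both diene isomers through one π-allyl intermediate. C-4, C-5 and the furanone centre are set beforehand by an organocatalytic Mukaiyama–Michael addition and a trans-selective lactone alkylation.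

Key step: step 13

Remark on names: ring A is numbered C-1 (ketone), C-2 (propenyl), C-4 (furanone-bearing), C-5 (hexenoyl-bearing); "Fur" stands for the (2R)-3-[(4-methoxyphenyl)methoxy]-2,4-dimethyl-5-oxo-2,5-dihydrofuran-2-yl group.

Assumption: racemic ethyl lactate is used because its stereocentre is erased in step 4, and the addition in step 6 is assumed to follow the syn (unlike) topicity known for 5-alkyl-2-silyloxyfurans with this catalyst class.

Step 1
Reactants: 1 ethyl lactate (racemic), 2 propanoyl chloride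
Product: 3 ethyl 2-(propanoyloxy)propanoate
Conditions: Et3N, DMAP (cat.), CH2Cl2, 0 °C → rt
Reagents that add atoms: propanoyl chloride 2, CCC(=O)Cl
Why: DMAP-catalysed acylation of the secondary alcohol by the acid chloride; no stereochemical issue arises.

Step 2
Reactants: 3 ethyl 2-(propanoyloxy)propanoate
Product: 4 4-hydroxy-3,5-dimethylfuran-2(5H)-one
Conditions: KOtBu, THF, 0 °C → rt; then 1 M HCl
Reagents that add atoms: none
Why: Dieckmann condensation, in which the propanoate enolate attacks the neighbouring ethyl ester (5-exo-trig) and the stable tetronate salt drives the reaction.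

Step 3
Reactants: 4 4-hydroxy-3,5-dimethylfuran-2(5H)-one, 5 (4-methoxyphenyl)methanol
Product: 6 4-[(4-methoxyphenyl)methoxy]-3,5-dimethylfuran-2(5H)-one
Conditions: PPh3, DIAD, THF, 0 °C → rt
Reagents that add atoms: (4-methoxyphenyl)methanol 5, COc1ccc(CO)cc1
Why: Mitsunobu alkylation of the strongly acidic tetronic acid should occur on O-4, giving a vinylogous 4-methoxybenzyl ester that is later removable with acid.

Step 4
Reactants: 6 4-[(4-methoxyphenyl)methoxy]-3,5-dimethylfuran-2(5H)-one
Product: 7 {[4-[(4-methoxyphenyl)methoxy]-3,5-dimethylfuran-2-yl]oxy}tri(propan-2-yl)silane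
Conditions: iPr3SiOTf, Et3N, CH2Cl2, 0 °C
Reagents that add atoms: tri(propan-2-yl)silyl trifluoromethanesulfonate, CC(C)[Si](C(C)C)(C(C)C)OS(=O)(=O)C(F)(F)F
Why: soft enolisation (O-silylation of the lactone carbonyl, removal of H-5 by the amine) should give the aromatic 2-silyloxyfuran needed for the Mukaiyama–Michael reaction.

Step 5
Reactants: 8 (but-3-en-1-yloxy)(tert-butyl)dimethylsilane, 9 (E)-but-2-enal
Product: 10 (E)-5-[(tert-butyldimethylsilyl)oxy]pent-2-enal
Conditions: second-generation Hoveyda–Grubbs catalyst, RuCl2(H2IMes)(=CH–C6H4-2-OiPr) (2 mol %), excess 9, CH2Cl2, 40 °C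
Reagents that add atoms: (E)-but-2-enal 9, C/C=C/C=O
Why: olefin cross-metathesis of a terminal alkene with an excess of the electron-poor partner should give the (E)-enal with loss of propene.

Step 6
Reactants: 7 the silyloxyfuran, 10 (E)-5-[(tert-butyldimethylsilyl)oxy]pent-2-enal
Product: 11 (3S)-5-[(tert-butyldimethylsilyl)oxy]-3-Fur-pentanal
Conditions: (2R,5R)-5-benzyl-2-tert-butyl-3-methylimidazolidin-4-one (20 mol %), 2,4-dinitrobenzoic acid (20 mol %), H2O (2 equiv), CH2Cl2, −70 °C
Reagents that add atoms: enal 10, O=C/C=C/CCO[Si](C)(C)C(C)(C)C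
Why: iminium-catalysed vinylogous Mukaiyama–Michael addition, in which the benzyl group of the (E)-iminium ion shields the Re face of enal C-3 and furan C-5 adds with its Re face to the Si face (unlike topicity, open transition state), setting the (3S) centre and the quaternary (R) centre.

Step 7
Reactants: 11 (3S)-5-[(tert-butyldimethylsilyl)oxy]-3-Fur-pentanal
Product: 14 (4S)-4-Fur-oxan-2-one, via silyl ether acid 12 (not isolated), via hydroxy acid 13 (not isolated)
Conditions: NaClO2, NaH2PO4, 2-methylbut-2-ene, t-BuOH/H2O, 0 °C → rt; then 1 M HCl, THF, rt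
Reagents that add atoms: sodium chlorite, [Na+].[O-]Cl=O
Why: Pinnick oxidation should convert the aldehyde into the acid without touching the vinylogous ester, after which aqueous acid removes the primary silyl ether and the 5-hydroxy acid lactonises.

Step 8
Reactants: 14 (4S)-4-Fur-oxan-2-one, 15 1,3,2-dioxathiolane 2,2-dioxide
Product: 18 (3R)-3-[(1S)-3-hydroxy-1-Fur-propyl]oxolan-2-one, via lithium alkyl sulfate 16 (not isolated), via hydroxyethyl δ-lactone 17 (not isolated)
Conditions: LiN(iPr)2, THF, −78 °C; 15, −78 → 0 °C; then H2SO4 (cat.), H2O (1 equiv), THF, rt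
Reagents that add atoms: 1,3,2-dioxathiolane 2,2-dioxide 15, O=S1(=O)OCCO1
Why: enolate alkylation by the cyclic sulfate (an epoxide equivalent) should occur anti to the bulky C-4 substituent and set the trans (3R) centre (this becomes the cis C-4/C-5 relation of ring A because the lactone carbonyl ends up as the exocyclic acyl group), after which hydrolysis of the sulfate monoester and acid-catalysed translactonisation to the less strained γ-lactone release the other arm as the free alcohol.

Step 9
Reactants: 18 (3R)-3-[(1S)-3-hydroxy-1-Fur-propyl]oxolan-2-one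
Product: 19 (3S)-3-Fur-3-[(3R)-2-oxooxolan-3-yl]propanal
Conditions: Dess–Martin periodinane, NaHCO3, CH2Cl2, 0 °C → rt
Reagents that add atoms: none
Why: buffered Dess–Martin oxidation of the primary alcohol should give the aldehyde without epimerising the lactone α-centre.

Step 10
Reactants: 19 (3S)-3-Fur-3-[(3R)-2-oxooxolan-3-yl]propanal, 20 triphenyl(prop-2-en-1-yl)phosphonium bromide
Product: 21 (3R)-3-[(1S)-1-Fur-hexa-3,5-dien-1-yl]oxolan-2-one (3E/3Z mixture)
Conditions: 20, n-BuLi, THF, −78 → 0 °C; then 19, −78 °C → rt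
Reagents that add atoms: prop-2-en-1-ylidene(triphenyl)phosphorane, C=CC=P(c1ccccc1)(c1ccccc1)c1ccccc1
Why: Wittig olefination with the semi-stabilised allyl ylide (generated from salt 20 with n-BuLi) is selective for the aldehyde over the lactone and should give an E/Z mixture at the new double bond, which is acceptable because step 13 is stereoconvergent.

Step 11
Reactants: 21 the diene lactone, 22 (E)-5-bromopent-2-ene
Product: 23 (3R,7E)-1-hydroxy-3-[(1S)-1-Fur-hexa-3,5-dien-1-yl]non-7-en-4-one
Conditions: 22, Li (1% Na), Et2O, −10 °C; then 21, THF, −78 °C; NH4Cl (aq)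
Reagents that add atoms: (E)-pent-3-en-1-yllithium, C/C=C/CC[Li]
Why: 1,2-addition of one equivalent of (E)-pent-3-en-1-yllithium (generated from bromide 22 with lithium metal) to the γ-lactone at −78 °C should stop at the lithium hemiketal and give the γ-hydroxy ketone on quenching, the vinylogous ester carbonyl and the diene being much less electrophilic.

Step 12
Reactants: 23 the γ-hydroxy ketone
Product: 24 (3R,7E)-3-[(1S)-1-Fur-hexa-3,5-dien-1-yl]-4-oxonon-7-enal
Conditions: Dess–Martin periodinane, NaHCO3, CH2Cl2, 0 °C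
Reagents that add atoms: none
Why: Dess–Martin oxidation of the open-chain hydroxy ketone (in equilibrium with its lactol) should give the 4-oxo aldehyde under neutral conditions that leave the ketone α-centre intact.

Step 13
Reactants: 24 the dienyl 4-oxo aldehyde (E/Z mixture)
Product: 25 (2S,4S,5R)-4-Fur-5-[(4E)-hex-4-enoyl]-2-[(1E)-prop-1-en-1-yl]cyclohexan-1-one
Conditions: RuHCl(CO)(PPh3)3 (10 mol %), toluene (0.02 M), 90 °C
Reagents that add atoms: none
Why: Proposed new method: the ruthenium hydride adds to the terminal CH2 of the diene (either geometrical isomer) to give a 1-methyl-3-alkyl π-allylruthenium that equilibrates syn/anti; its σ-form bound at the methyl-bearing carbon delivers the other allyl terminus (future C-2) to the aldehyde carbon (future C-1) through a closed chair-like transition state, and β-hydride elimination from the ruthenium alkoxide releases the ketone and regenerates the hydride, a net intramolecular diene hydroacylation. The closest known chemistry is the intermolecular ruthenium-hydride-catalysed coupling of aldehydes with 1,3-dienes to β,γ-unsaturated ketones and the nickel-hydride-mediated cyclisation of dienyl aldehydes to 2-propenylcycloalkanols. Ring A closes by a 6-exo-trig carbonyl addition, since attack at the distal allyl terminus would require an eight-membered ring. The (E)-propenyl geometry should follow from the syn π-allyl (methyl pseudo-equatorial), and C-2 is expected (S) because the alkenyl arm sits equatorial in the chair, cis to the equatorial furanone group at C-4; as an allylic α-keto centre it can also drift to this more stable configuration. The step needs chemoselectivity for the aldehyde over the ketone and for the terminal diene over the 1,2-disubstituted hexenoyl alkene, which the faster insertion of aldehydes and the faster hydrometalation of terminal dienes should secure. C-4, C-5 and the furanone centre are not touched under these neutral conditions.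

Step 14
Reactants: 25 the protected cyclohexanone
Product: 26 (2S,4S,5R)-5-[(4E)-hex-4-enoyl]-4-[(2R)-3-hydroxy-2,4-dimethyl-5-oxo-2,5-dihydrofuran-2-yl]-2-[(1E)-prop-1-en-1-yl]cyclohexan-1-one (target, CNP0546498.1)
Conditions: CF3CO2H/CH2Cl2 (1:9), anisole, 0 °C
Reagents that add atoms: none
Why: acidolysis of the 4-methoxybenzyl vinylogous ester (SN1 cleavage, cation trapped by anisole) should free the tetronic acid, and cold, short exposure avoids alkene migration or epimerisation.

Compound list
1 | ethyl 2-hydroxypropanoate (ethyl lactate, racemic) | CCOC(=O)C(C)O | starting material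
2 | propanoyl chloride | CCC(=O)Cl | starting material
3 | ethyl 2-(propanoyloxy)propanoate (racemic) | CCOC(=O)C(C)OC(=O)CC | intermediate
4 | 4-hydroxy-3,5-dimethylfuran-2(5H)-one (racemic) | CC1OC(=O)C(C)=C1O | intermediate
5 | (4-methoxyphenyl)methanol | COc1ccc(CO)cc1 | starting material
6 | 4-[(4-methoxyphenyl)methoxy]-3,5-dimethylfuran-2(5H)-one (racemic) | CC1OC(=O)C(C)=C1OCc1ccc(OC)cc1 | intermediate
7 | {[4-[(4-methoxyphenyl)methoxy]-3,5-dimethylfuran-2-yl]oxy}tri(propan-2-yl)silane | Cc1oc(O[Si](C(C)C)(C(C)C)C(C)C)c(C)c1OCc1ccc(OC)cc1 | intermediate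
8 | (but-3-en-1-yloxy)(tert-butyl)dimethylsilane | C=CCCO[Si](C)(C)C(C)(C)C | starting material
9 | (E)-but-2-enal | C/C=C/C=O | starting material
10 | (E)-5-[(tert-butyldimethylsilyl)oxy]pent-2-enal | O=C/C=C/CCO[Si](C)(C)C(C)(C)C | intermediate
11 | (3S)-5-[(tert-butyldimethylsilyl)oxy]-3-Fur-pentanal | O=CC[C@H](CCO[Si](C)(C)C(C)(C)C)[C@@]1(C)OC(=O)C(C)=C1OCc2ccc(OC)cc2 | intermediate
12 | (3S)-5-[(tert-butyldimethylsilyl)oxy]-3-Fur-pentanoic acid | OC(=O)C[C@H](CCO[Si](C)(C)C(C)(C)C)[C@@]1(C)OC(=O)C(C)=C1OCc2ccc(OC)cc2 | intermediate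
13 | (3S)-5-hydroxy-3-Fur-pentanoic acid | OC(=O)C[C@H](CCO)[C@@]1(C)OC(=O)C(C)=C1OCc2ccc(OC)cc2 | intermediate
14 | (4S)-4-Fur-oxan-2-one | O=C1C[C@H](CCO1)[C@@]2(C)OC(=O)C(C)=C2OCc3ccc(OC)cc3 | intermediate
15 | 1,3,2-dioxathiolane 2,2-dioxide | O=S1(=O)OCCO1 | starting material
16 | lithium 2-[(3R,4S)-2-oxo-4-Fur-oxan-3-yl]ethyl sulfate | O=C1OCC[C@@H]([C@H]1CCOS(=O)(=O)[O-])[C@@]2(C)OC(=O)C(C)=C2OCc3ccc(OC)cc3.[Li+] | intermediate
17 | (3R,4S)-3-(2-hydroxyethyl)-4-Fur-oxan-2-one | O=C1OCC[C@@H]([C@H]1CCO)[C@@]2(C)OC(=O)C(C)=C2OCc3ccc(OC)cc3 | intermediate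
18 | (3R)-3-[(1S)-3-hydroxy-1-Fur-propyl]oxolan-2-one | O=C1OCC[C@@H]1[C@H](CCO)[C@@]2(C)OC(=O)C(C)=C2OCc3ccc(OC)cc3 | intermediate
19 | (3S)-3-Fur-3-[(3R)-2-oxooxolan-3-yl]propanal | O=C1OCC[C@@H]1[C@H](CC=O)[C@@]2(C)OC(=O)C(C)=C2OCc3ccc(OC)cc3 | intermediate
20 | triphenyl(prop-2-en-1-yl)phosphonium bromide | C=CC[P+](c1ccccc1)(c1ccccc1)c1ccccc1.[Br-] | starting material
21 | (3R)-3-[(1S)-1-Fur-hexa-3,5-dien-1-yl]oxolan-2-one, mixture of 3E and 3Z isomers (double bond left undefined in the SMILES) | O=C1OCC[C@@H]1[C@H](CC=CC=C)[C@@]2(C)OC(=O)C(C)=C2OCc3ccc(OC)cc3 | intermediate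
22 | (E)-5-bromopent-2-ene | C/C=C/CCBr | starting material
23 | (3R,7E)-1-hydroxy-3-[(1S)-1-Fur-hexa-3,5-dien-1-yl]non-7-en-4-one, diene as E/Z mixture | C/C=C/CCC(=O)[C@H](CCO)[C@H](CC=CC=C)[C@@]1(C)OC(=O)C(C)=C1OCc2ccc(OC)cc2 | intermediate
24 | (3R,7E)-3-[(1S)-1-Fur-hexa-3,5-dien-1-yl]-4-oxonon-7-enal, diene as E/Z mixture | C/C=C/CCC(=O)[C@H](CC=O)[C@H](CC=CC=C)[C@@]1(C)OC(=O)C(C)=C1OCc2ccc(OC)cc2 | intermediate
25 | (2S,4S,5R)-4-Fur-5-[(4E)-hex-4-enoyl]-2-[(1E)-prop-1-en-1-yl]cyclohexan-1-one | C/C=C/CCC(=O)[C@@H]1CC(=O)[C@H](/C=C/C)C[C@@H]1[C@@]2(C)OC(=O)C(C)=C2OCc3ccc(OC)cc3 | intermediate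
26 | (2S,4S,5R)-5-[(4E)-hex-4-enoyl]-4-[(2R)-3-hydroxy-2,4-dimethyl-5-oxo-2,5-dihydrofuran-2-yl]-2-[(1E)-prop-1-en-1-yl]cyclohexan-1-one | C/C=C/CCC(=O)[C@@H]1CC(=O)[C@H](/C=C/C)C[C@@H]1[C@@]1(C)OC(=O)C(C)=C1O | target

Total step count: 14. Longest linear sequence: 13 steps (steps 1–4 and 6–14, from ethyl lactate); step 5 is a one-step side branch.

Steps most likely to fail

Step 13 (proposed new method). The ruthenium hydride may instead walk the hexenoyl double bond or move the new β,γ-double bond into conjugation, decarbonylate the aldehyde, or insert too slowly at the hindered tether. The fallback sets out from 24 and uses the known nickel-hydride reductive cyclisation of dienyl aldehydes. With Ni(cod)2 [bis(cycloocta-1,5-diene)nickel, zerovalent nickel] (10 mol %), PPh3 and Et3SiH in THF at rt, the π-allylnickel formed from the diene adds to the aldehyde and the alkoxide is silylated, giving {[(4S,5R)-4-Fur-5-[(4E)-hex-4-enoyl]-2-[(1E)-prop-1-en-1-yl]cyclohexyl]oxy}triethylsilane F1 as a mixture at C-1 and C-2. AcOH/THF/H2O removes the silyl group to give (4S,5R)-4-Fur-5-[(4E)-hex-4-enoyl]-2-[(1E)-prop-1-en-1-yl]cyclohexan-1-ol F2. Dess–Martin oxidation, with brief Et3N treatment if needed to bring C-2 to the equatorial configuration, returns to 25.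

Step 6. With the fully substituted alkoxyfuran the furan-face selectivity may be low or of the opposite sense, which would give the wrong relative configuration between the quaternary centre and C-3. The fallback uses the fact that both arms on C-3 are two-carbon chains that differ only in oxidation level, so the C-3 epimer leads to the same lactone once their roles are exchanged. It sets out from 7 and 10 with the (2S,5S)-catalyst (like topicity), giving (3R)-5-[(tert-butyldimethylsilyl)oxy]-3-Fur-pentanal F3. NaBH4 in MeOH gives (3S)-5-[(tert-butyldimethylsilyl)oxy]-3-Fur-pentan-1-ol F4, and Ac2O/pyridine gives (3S)-5-[(tert-butyldimethylsilyl)oxy]-3-Fur-pentyl acetate F5. HF·pyridine gives (3R)-5-hydroxy-3-Fur-pentyl acetate F6, and TEMPO/PhI(OAc)2 in MeCN/H2O gives (3S)-5-acetoxy-3-Fur-pentanoic acid F7. K2CO3 in MeOH followed by 1 M HCl returns to 13, which lactonises to 14.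

Step 8. C-alkylation of the hindered lactone enolate by the cyclic sulfate may be slow and may lose out to proton transfer or decomposition of the electrophile. The fallback sets out from 14 and introduces the arm as an allyl group. LiN(iPr)2 followed by allyl bromide in THF at −78 °C gives (3R,4S)-4-Fur-3-(prop-2-en-1-yl)oxan-2-one F8, again trans. Lemieux–Johnson cleavage (OsO4 cat., NaIO4, 2,6-lutidine, dioxane/H2O) gives 2-[(3R,4S)-2-oxo-4-Fur-oxan-3-yl]acetaldehyde F9. NaBH4 at 0 °C returns to 17, which is equilibrated to 18 with TsOH (cat.) in CH2Cl2.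

Further compounds
F1 | step 13 | {[(4S,5R)-4-Fur-5-[(4E)-hex-4-enoyl]-2-[(1E)-prop-1-en-1-yl]cyclohexyl]oxy}triethylsilane (mixture at C-1 and C-2) | C/C=C/CCC(=O)[C@@H]1CC(O[Si](CC)(CC)CC)C(/C=C/C)C[C@@H]1[C@@]2(C)OC(=O)C(C)=C2OCc3ccc(OC)cc3
F2 | step 13 | (4S,5R)-4-Fur-5-[(4E)-hex-4-enoyl]-2-[(1E)-prop-1-en-1-yl]cyclohexan-1-ol (mixture at C-1 and C-2) | C/C=C/CCC(=O)[C@@H]1CC(O)C(/C=C/C)C[C@@H]1[C@@]2(C)OC(=O)C(C)=C2OCc3ccc(OC)cc3
F3 | step 6 | (3R)-5-[(tert-butyldimethylsilyl)oxy]-3-Fur-pentanal | O=CC[C@@H](CCO[Si](C)(C)C(C)(C)C)[C@@]1(C)OC(=O)C(C)=C1OCc2ccc(OC)cc2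
F4 | step 6 | (3S)-5-[(tert-butyldimethylsilyl)oxy]-3-Fur-pentan-1-ol | OCC[C@@H](CCO[Si](C)(C)C(C)(C)C)[C@@]1(C)OC(=O)C(C)=C1OCc2ccc(OC)cc2
F5 | step 6 | (3S)-5-[(tert-butyldimethylsilyl)oxy]-3-Fur-pentyl acetate | CC(=O)OCC[C@@H](CCO[Si](C)(C)C(C)(C)C)[C@@]1(C)OC(=O)C(C)=C1OCc2ccc(OC)cc2
F6 | step 6 | (3R)-5-hydroxy-3-Fur-pentyl acetate | CC(=O)OCC[C@@H](CCO)[C@@]1(C)OC(=O)C(C)=C1OCc2ccc(OC)cc2
F7 | step 6 | (3S)-5-acetoxy-3-Fur-pentanoic acid | CC(=O)OCC[C@@H](CC(=O)O)[C@@]1(C)OC(=O)C(C)=C1OCc2ccc(OC)cc2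
F8 | step 8 | (3R,4S)-4-Fur-3-(prop-2-en-1-yl)oxan-2-one | O=C1OCC[C@@H]([C@H]1CC=C)[C@@]2(C)OC(=O)C(C)=C2OCc3ccc(OC)cc3
F9 | step 8 | 2-[(3R,4S)-2-oxo-4-Fur-oxan-3-yl]acetaldehyde | O=C1OCC[C@@H]([C@H]1CC=O)[C@@]2(C)OC(=O)C(C)=C2OCc3ccc(OC)cc3
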